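(The data come from a simulation with made-up constants, noise included.)

Divide the fall of E (substrate) by the fall of Z (activator), which E meets on the way to the ring Q, and time drops out.

all flasks: E 0.013 M
- Saturday's: Z 0.013 M; D 1.3 mM; the very flask that is asked about, followed so far
- flask: Z 0.0130 M; D 1.30 mM; time 6.0 d

Saturday's run (percent of the E charged)

| time / h | Q / % | E / % |
|---|---|---|
| 20.0 | 38 | 33 |
| 40.0 | 46 | 25 |
| 60.0 | 47 | 24 |
| 96.0 | 50 | 22 |

(readings scatter by 1.5 percentage points)

- Q, in percent of the E first charged, at 6.0 d
- what to do for the largest gain in Q; "none" if nothing gains more than 2 percentage points (spring / midnight / dusk / summer / none)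
- Q present, with what was taken out counted in, in percent of the E first charged, after midnight
- Q present, with what was taken out counted in, in percent of the E first charged, after dusk

- spring: at 6.0 d add Z, 100% of the amount charged, then wait 40 h
- midnight: at 6.0 d add E, 50.0% of the amount charged, then wait 40 h
- dusk: at 6.0 d take out 90% of the Q then present, then wait 40 h
- summer: change nothing and wait 40 h more

- Q that was removed still counts
- additions bring no volume worth counting

Saturday's run is this flask itself. From 60.0 h on it barely moves: between the last two readings E shifts 2 percentage points against a scatter of 1.5 points, so I set time aside. Z was never read, so I commit myself: I take the stall at E 22% to mean that Z has ended, not that a balance stands. Then T, the E spent per Z charged 0.780, is a reading. Two amounts remain: the E charged, and the E that the Z charge can spend. The second over the first in this flask is 0.780, below one, which makes Z the limiting reagent.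

So I expect Q near 50%, and no gain from fresh E, from removal or from waiting. Spring's new Z can spend 78.0% of the E charge, more than the 22% still there, so I choose spring, with a gain near 14 points at the Q per E spent so far.

The forecast reads the stall otherwise, since “the stall looks like reversibility”: Q 51%, best midnight, 70% after midnight, 60% after dusk.

The flask gives Q 51.4% and best spring: spring gains 17 points, midnight 0.043 points, dusk 0.031 points, waiting 0.031 points. After midnight Q stands at 51.4%, and after dusk, with what was taken out counted in, at 51.4%.

    Z → J (k = 6.90 × 10⁻⁶ s⁻¹)
    D + X → G (k = 6.90 × 10⁻⁴ L mol⁻¹ s⁻¹)
    E + Z → X (k = 0.00190 L mol⁻¹ s⁻¹)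
    X → Q (k = 4.90 × 10⁻⁵ s⁻¹)
    E + X → L (k = 0.00190 L mol⁻¹ s⁻¹)

At 144 h this flask holds Z at 0.073% of its charge beside E at 22%, and Z is first to run out. Take the neighbour flask with Z at 0.052 M, which is 4.00 equiv to E, everything else as charged. The same reckoning gives T times Z over E as 3.12, above one, so E should be first to run out there. That neighbour ends with Q 82.7%, Z at 2.1% of its charge, and E at 0%.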